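**Plan**
1. Target 35 has seven benzene rings, lettered A to G from the 2,4,6-trihydroxyphenyl end, joined by six diaryl ether oxygens. It has no stereocentre and no other stereogenic element, so no stereochemistry has to be set.
2. Enabling feature: in ring A the ether carbon C1 sits between the hydroxylated carbons C2 and C6, as C2 of a malonate sits between its two carbonyl carbons. C3–C4(OH)–C5 matches the CH2–CO–CH2 core of a 3-oxopentanedioate. The retrosynthesis therefore cuts the ring A bonds C2–C3 and C5–C6, and the A–O–B oxygen is carried in as the sp3 C–O bond of a 2-aryloxymalonate.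
3. The other cuts are five aryl C–O bonds. The first is O–C1 of ring D, which splits the target into an ABC trimer and a DEFG tetramer. The B/C, D/E, E/F and F/G ethers follow. All five are Cu-catalysed Ullmann couplings, and a formyl group on the incoming ring serves as the masked next phenol (Baeyer–Villiger).
4. Forward: ring B phenol 4 → aryloxymalonate 6 → ring A built (step 4) → AB phenol 13 → ring C added → trimer phenol 19. In parallel, G + F, then E, then D give tetramer bromide 32. Coupling 19 + 32 gives octadecamethyl ether 33, and BBr3 then gives 35.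

Key step: step 4

Remark: in every ring C1 is the carbon bound to the ether oxygen that leads toward ring A (in ring A, the carbon bound to the A–B oxygen). Compounds 1, 5, 7, 14, 20, 21, 25 and 29 are taken to be catalogue chemicals.

**Step 1**
Reactants: 1 syringaldehyde (4-hydroxy-3,5-dimethoxybenzaldehyde)
Product: 2 4-(benzyloxy)-3,5-dimethoxybenzaldehyde
Conditions: BnBr, K2CO3, DMF, 60 °C
Reagents that add atoms: benzyl bromide, BrCc1ccccc1
Why: Williamson etherification of the acidic phenoxide with a reactive benzylic halide should go cleanly and installs the one protecting group that is orthogonal to the methyl ethers.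

**Step 2**
Reactants: 2 4-(benzyloxy)-3,5-dimethoxybenzaldehyde
Product: 4 4-(benzyloxy)-3,5-dimethoxyphenol, via aryl formate 3 (not isolated)
Conditions: mCPBA, CH2Cl2, 0 °C to rt; aq NaHCO3 wash; then K2CO3 (cat.), MeOH, rt
Reagents that add atoms: mCPBA (3-chloroperoxybenzoic acid), OOC(=O)c1cccc(Cl)c1
Why: In this Baeyer–Villiger oxidation the oxygen-rich aryl group should migrate in preference to hydride, and base-catalysed methanolysis of the formate frees the ring B phenol without touching the benzyl ether.

**Step 3**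
Reactants: 4 4-(benzyloxy)-3,5-dimethoxyphenol; 5 dimethyl 2-chloromalonate
Product: 6 dimethyl 2-[4-(benzyloxy)-3,5-dimethoxyphenoxy]malonate
Conditions: K2CO3, acetone, reflux
Reagents that add atoms: none
Why: SN2 displacement of chloride from the doubly carbonyl-activated carbon by an unhindered phenoxide (Williamson type) is the established route to 2-aryloxymalonates and makes the future A–O–B linkage as an ordinary sp3 C–O bond.

**Step 4**
Reactants: 6 dimethyl 2-[4-(benzyloxy)-3,5-dimethoxyphenoxy]malonate; 7 dimethyl 3-oxopentanedioate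
Product: 9 dimethyl 5-[4-(benzyloxy)-3,5-dimethoxyphenoxy]-2,4,6-trihydroxybenzene-1,3-dicarboxylate, via open-chain triester 8 (not isolated)
Conditions: 7, NaOMe (1.05 equiv), MeOH, 0 °C; add 6, NaOMe (2.5 equiv more), MeOH then toluene (MeOH distilled off), 65 to 105 °C, Ar; then 1 M HCl, 0 °C
Reagents that add atoms: none
Why: Proposed new method: the preformed sodium enolate of 7 should attack one ester carbonyl of 6 and expel methoxide (Claisen C-acylation) to give open-chain triester 8, whose second activated methylene is then deprotonated and closes onto the remaining malonate ester in a 6-exo-trig Dieckmann cyclisation, so that the ring A bonds C2–C3 and C5–C6 are both made in one flask. The resulting cyclohexane-1,3,5-trione enolises at once to the benzenetriol, and its deprotonation by the excess methoxide is the irreversible sink that pulls all the preceding reversible acyl transfers, including reopening of any O-acylated or pyranone material, toward 9. The closest known reaction types are the alkoxide-mediated condensation of unsubstituted malonic esters with 3-oxopentanedioic esters to phloroglucinoldicarboxylates and the NaOMe-mediated [3+3] condensation of 2-aryloxymalonates with amidines to 5-aryloxypyrimidine-4,6-diols, and the new element is the pairing of a 2-aryloxymalonate with a carbon 1,3-dinucleophile. No stereocentre remains, because the sp3 CH centres of 8 become aromatic carbons. Regiochemistry needs no control since both partners are symmetrical and only one six-membered carbocycle can result, while chemoselectivity against aldol-type self-condensation of 7 is sought by turning 7 completely into its enolate before 6 is added, which leaves no free ketone as acceptor. The aryloxy group helps by making both ester carbonyls of 6 more electrophilic through induction, and it cannot be lost by beta-elimination because it sits alpha to the carbonyl groups throughout.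

**Step 5**
Reactants: 9 dimethyl 5-[4-(benzyloxy)-3,5-dimethoxyphenoxy]-2,4,6-trihydroxybenzene-1,3-dicarboxylate
Product: 11 2-[4-(benzyloxy)-3,5-dimethoxyphenoxy]benzene-1,3,5-triol, via isophthalic diacid 10 (not isolated)
Conditions: KOH (3 M aq), MeOH, reflux, Ar; then HCl to pH 1–2, 60 °C
Reagents that add atoms: KOH, [K+].[OH-] (its oxygen stands only in the unisolated diacid 10 and leaves again as CO2)
Why: Ester saponification followed by decarboxylation should be easy because phloroglucinolcarboxylic acids lose CO2 through their beta-keto acid tautomers on gentle warming, and the benzyl and diaryl ethers tolerate aqueous alkali and dilute acid.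

**Step 6**
Reactants: 11 2-[4-(benzyloxy)-3,5-dimethoxyphenoxy]benzene-1,3,5-triol
Product: 12 2-[4-(benzyloxy)-3,5-dimethoxyphenoxy]-1,3,5-trimethoxybenzene
Conditions: Me2SO4 (4 equiv), K2CO3, acetone, reflux
Reagents that add atoms: dimethyl sulfate, COS(=O)(=O)OC
Why: Williamson-type O-methylation with the hard electrophile dimethyl sulfate and a weak carbonate base is the standard way to turn phloroglucinols into their trimethyl ethers while keeping C-methylation low.

**Step 7**
Reactants: 12 2-[4-(benzyloxy)-3,5-dimethoxyphenoxy]-1,3,5-trimethoxybenzene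
Product: 13 2,6-dimethoxy-4-(2,4,6-trimethoxyphenoxy)phenol
Conditions: H2 (1 atm), Pd/C, EtOAc–MeOH, rt
Reagents that add atoms: none
Why: Catalytic hydrogenolysis cleaves only the benzylic C–O bond and leaves methyl and diaryl ethers untouched, which uncovers the ring B C4 phenol.

**Step 8**
Reactants: 14 5-bromo-1,2,3-trimethoxybenzene
Product: 16 6-bromo-2,3,4-trimethoxybenzaldehyde, via chloro(methoxy)methyl arene 15 (not isolated)
Conditions: Cl2CHOMe, TiCl4, CH2Cl2, −10 to 0 °C; then ice–water
Reagents that add atoms: dichloromethyl methyl ether, COC(Cl)Cl; water, O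
Why: In this Rieche formylation the two free positions of 14 are equivalent and each lies ortho and para to methoxy groups, so a single aldehyde with bromine ortho to the formyl group should result.

**Step 9**
Reactants: 13 2,6-dimethoxy-4-(2,4,6-trimethoxyphenoxy)phenol; 16 6-bromo-2,3,4-trimethoxybenzaldehyde
Product: 17 6-[2,6-dimethoxy-4-(2,4,6-trimethoxyphenoxy)phenoxy]-2,3,4-trimethoxybenzaldehyde
Conditions: CuI (10 mol %), picolinic acid (20 mol %), K3PO4, DMSO, 90 °C, Ar
Reagents that add atoms: none
Why: In this Ullmann-type diaryl ether synthesis the ortho-formyl group activates a C–Br bond that has only one ortho substituent, and the CuI–picolinic acid system is established for di-ortho-substituted electron-rich phenols, with argon keeping 13 from oxidising.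

**Step 10**
Reactants: 17 6-[2,6-dimethoxy-4-(2,4,6-trimethoxyphenoxy)phenoxy]-2,3,4-trimethoxybenzaldehyde
Product: 19 6-[2,6-dimethoxy-4-(2,4,6-trimethoxyphenoxy)phenoxy]-2,3,4-trimethoxyphenol, via trimer formate 18 (not isolated)
Conditions: mCPBA (1.1 equiv), CH2Cl2, 0 °C; aq NaHCO3 wash; then K2CO3 (cat.), MeOH, rt, Ar
Reagents that add atoms: mCPBA (3-chloroperoxybenzoic acid), OOC(=O)c1cccc(Cl)c1
Why: In this Baeyer–Villiger oxidation the migrating ring C carbon has two ortho and one para oxygen donors, so aryl migration should be fast enough at 0 °C to use up the single equivalent of peracid before the electron-rich rings A and B are attacked.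

**Step 11**
Reactants: 20 3,4,5-trimethoxyphenol; 21 4-bromo-3,5-dimethoxybenzaldehyde
Product: 22 3,5-dimethoxy-4-(3,4,5-trimethoxyphenoxy)benzaldehyde
Conditions: CuI (10 mol %), picolinic acid (20 mol %), K3PO4, DMSO, 90 °C, Ar
Reagents that add atoms: none
Why: This Ullmann-type coupling pairs an unhindered electron-rich phenol with a bromide activated by its para-formyl group, an electronic match that should offset the two flanking methoxy groups.

**Step 12**
Reactants: 22 3,5-dimethoxy-4-(3,4,5-trimethoxyphenoxy)benzaldehyde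
Product: 24 3,5-dimethoxy-4-(3,4,5-trimethoxyphenoxy)phenol, via dimer formate 23 (not isolated)
Conditions: mCPBA, CH2Cl2, 0 °C to rt; aq NaHCO3 wash; then K2CO3 (cat.), MeOH, rt
Reagents that add atoms: mCPBA (3-chloroperoxybenzoic acid), OOC(=O)c1cccc(Cl)c1
Why: Baeyer–Villiger oxidation of a 3,4,5-trioxygenated benzaldehyde, the same substrate type as in step 2, should give the formate by aryl migration, and methanolysis then frees the unhindered ring F C1 phenol.

**Step 13**
Reactants: 24 3,5-dimethoxy-4-(3,4,5-trimethoxyphenoxy)phenol; 25 2-bromo-3,4,5-trimethoxybenzaldehyde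
Product: 26 2-[3,5-dimethoxy-4-(3,4,5-trimethoxyphenoxy)phenoxy]-3,4,5-trimethoxybenzaldehyde
Conditions: CuI (10 mol %), picolinic acid (20 mol %), K3PO4, DMSO, 90 °C, Ar
Reagents that add atoms: none
Why: In this Ullmann-type coupling the phenol has two free ortho positions and the bromide is activated by its ortho-formyl group, so the crowded ring E C2–O bond is formed from the easier polarity.

**Step 14**
Reactants: 26 2-[3,5-dimethoxy-4-(3,4,5-trimethoxyphenoxy)phenoxy]-3,4,5-trimethoxybenzaldehyde
Product: 28 2-[3,5-dimethoxy-4-(3,4,5-trimethoxyphenoxy)phenoxy]-3,4,5-trimethoxyphenol, via trimer formate 27 (not isolated)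
Conditions: mCPBA, CH2Cl2, 0 °C to rt; aq NaHCO3 wash; then K2CO3 (cat.), MeOH, rt
Reagents that add atoms: mCPBA (3-chloroperoxybenzoic acid), OOC(=O)c1cccc(Cl)c1
Why: In this Baeyer–Villiger oxidation the ortho-aryloxy and para-methoxy donors favour aryl migration, which converts the formyl carbon site into the ring E C1 phenol after methanolysis.

**Step 15**
Reactants: 29 4-bromo-2-methoxyphenol
Product: 30 4-bromo-2-iodo-6-methoxyphenol
Conditions: NIS, TsOH·H2O (cat.), MeCN, rt
Reagents that add atoms: N-iodosuccinimide, O=C1CCC(=O)N1I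
Why: Electrophilic aromatic iodination is directed by the free hydroxyl group, whose para and one ortho position are blocked, so iodine should enter the remaining ortho position as it does in other 4-substituted guaiacols.

**Step 16**
Reactants: 30 4-bromo-2-iodo-6-methoxyphenol
Product: 31 5-bromo-1-iodo-2,3-dimethoxybenzene
Conditions: MeI, K2CO3, acetone, reflux
Reagents that add atoms: iodomethane, CI
Why: Williamson methylation of the acidic dihalophenol is routine and gives the ring D unit with two halogens of different reactivity.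

**Step 17**
Reactants: 28 2-[3,5-dimethoxy-4-(3,4,5-trimethoxyphenoxy)phenoxy]-3,4,5-trimethoxyphenol; 31 5-bromo-1-iodo-2,3-dimethoxybenzene
Product: 32 5-bromo-1-{2-[3,5-dimethoxy-4-(3,4,5-trimethoxyphenoxy)phenoxy]-3,4,5-trimethoxyphenoxy}-2,3-dimethoxybenzene
Conditions: 31 (1.5 equiv), CuI (10 mol %), picolinic acid (20 mol %), K3PO4, DMSO, 75 °C, Ar
Reagents that add atoms: none
Why: In this chemoselective Ullmann-type coupling the C–I bond reacts with the monovalent copper phenoxide much faster than the C–Br bond, so with excess 31 at moderate temperature the bromide at ring D C1 should survive as the handle for the fragment union.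

**Step 18**
Reactants: 19 6-[2,6-dimethoxy-4-(2,4,6-trimethoxyphenoxy)phenoxy]-2,3,4-trimethoxyphenol; 32 5-bromo-1-{2-[3,5-dimethoxy-4-(3,4,5-trimethoxyphenoxy)phenoxy]-3,4,5-trimethoxyphenoxy}-2,3-dimethoxybenzene
Product: 33 octadecamethyl ether of the target (rings A to G fully connected, every hydroxyl of 35 as methoxy)
Conditions: CuI (20 mol %), picolinic acid (40 mol %), K3PO4, DMSO, 105 °C, Ar
Reagents that add atoms: none
Why: This Ullmann-type fragment union puts the steric load on the phenol only, because the bromide at ring D C1 has hydrogen at both ortho positions, a combination within the known scope of the CuI–picolinic acid system.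

**Step 19**
Reactants: 33 octadecamethyl ether of the target
Product: 35 target CNP0130704.0, via octadecakis(dibromoboryl) ether 34 (not isolated)
Conditions: BBr3 (about 45 equiv, 1 M in CH2Cl2), −78 °C to rt, Ar; then H2O, 0 °C; degassed solvents for isolation
Reagents that add atoms: BBr3, BrB(Br)Br (boron and bromine stand only in the unisolated 34, drawn in its simplest form)
Why: In this Lewis acid mediated aryl methyl ether cleavage BBr3 binds each methoxy oxygen and bromide removes the methyl group by SN2, whereas the six diaryl ether oxygens carry no sp3 carbon and stay intact, so hydrolysis of the boron aryloxides should free all eighteen phenols.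

**Compound list**
1 | syringaldehyde (4-hydroxy-3,5-dimethoxybenzaldehyde) | COc1cc(C=O)cc(OC)c1O | starting material
2 | 4-(benzyloxy)-3,5-dimethoxybenzaldehyde | COc1cc(C=O)cc(OC)c1OCc1ccccc1 | intermediate
3 | 4-(benzyloxy)-3,5-dimethoxyphenyl formate (not isolated) | COc1cc(OC=O)cc(OC)c1OCc1ccccc1 | intermediate
4 | 4-(benzyloxy)-3,5-dimethoxyphenol | COc1cc(O)cc(OC)c1OCc1ccccc1 | intermediate
5 | dimethyl 2-chloromalonate | COC(=O)C(Cl)C(=O)OC | starting material
6 | dimethyl 2-[4-(benzyloxy)-3,5-dimethoxyphenoxy]malonate | COC(=O)C(Oc1cc(OC)c(OCc2ccccc2)c(OC)c1)C(=O)OC | intermediate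
7 | dimethyl 3-oxopentanedioate | COC(=O)CC(=O)CC(=O)OC | starting material
8 | trimethyl 1-[4-(benzyloxy)-3,5-dimethoxyphenoxy]-2,4-dioxopentane-1,3,5-tricarboxylate (not isolated, configurationally labile) | COC(=O)CC(=O)C(C(=O)OC)C(=O)C(Oc1cc(OC)c(OCc2ccccc2)c(OC)c1)C(=O)OC | intermediate
9 | dimethyl 5-[4-(benzyloxy)-3,5-dimethoxyphenoxy]-2,4,6-trihydroxybenzene-1,3-dicarboxylate | COC(=O)c1c(O)c(C(=O)OC)c(O)c(Oc2cc(OC)c(OCc3ccccc3)c(OC)c2)c1O | intermediate
10 | 5-[4-(benzyloxy)-3,5-dimethoxyphenoxy]-2,4,6-trihydroxybenzene-1,3-dicarboxylic acid (not isolated) | OC(=O)c1c(O)c(C(O)=O)c(O)c(Oc2cc(OC)c(OCc3ccccc3)c(OC)c2)c1O | intermediate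
11 | 2-[4-(benzyloxy)-3,5-dimethoxyphenoxy]benzene-1,3,5-triol | Oc1cc(O)c(Oc2cc(OC)c(OCc3ccccc3)c(OC)c2)c(O)c1 | intermediate
12 | 2-[4-(benzyloxy)-3,5-dimethoxyphenoxy]-1,3,5-trimethoxybenzene | COc1cc(OC)c(Oc2cc(OC)c(OCc3ccccc3)c(OC)c2)c(OC)c1 | intermediate
13 | 2,6-dimethoxy-4-(2,4,6-trimethoxyphenoxy)phenol | COc1cc(OC)c(Oc2cc(OC)c(O)c(OC)c2)c(OC)c1 | intermediate
14 | 5-bromo-1,2,3-trimethoxybenzene | COc1cc(Br)cc(OC)c1OC | starting material
15 | 1-bromo-2-[chloro(methoxy)methyl]-3,4,5-trimethoxybenzene (not isolated, racemic) | COC(Cl)c1c(Br)cc(OC)c(OC)c1OC | intermediate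
16 | 6-bromo-2,3,4-trimethoxybenzaldehyde | O=Cc1c(Br)cc(OC)c(OC)c1OC | intermediate
17 | 6-[2,6-dimethoxy-4-(2,4,6-trimethoxyphenoxy)phenoxy]-2,3,4-trimethoxybenzaldehyde | O=Cc1c(OC)c(OC)c(OC)cc1Oc1c(OC)cc(Oc2c(OC)cc(OC)cc2OC)cc1OC | intermediate
18 | 6-[2,6-dimethoxy-4-(2,4,6-trimethoxyphenoxy)phenoxy]-2,3,4-trimethoxyphenyl formate (not isolated) | O=COc1c(OC)c(OC)c(OC)cc1Oc1c(OC)cc(Oc2c(OC)cc(OC)cc2OC)cc1OC | intermediate
19 | 6-[2,6-dimethoxy-4-(2,4,6-trimethoxyphenoxy)phenoxy]-2,3,4-trimethoxyphenol | Oc1c(OC)c(OC)c(OC)cc1Oc1c(OC)cc(Oc2c(OC)cc(OC)cc2OC)cc1OC | intermediate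
20 | 3,4,5-trimethoxyphenol | COc1cc(O)cc(OC)c1OC | starting material
21 | 4-bromo-3,5-dimethoxybenzaldehyde | COc1cc(C=O)cc(OC)c1Br | starting material
22 | 3,5-dimethoxy-4-(3,4,5-trimethoxyphenoxy)benzaldehyde | COc1cc(C=O)cc(OC)c1Oc1cc(OC)c(OC)c(OC)c1 | intermediate
23 | 3,5-dimethoxy-4-(3,4,5-trimethoxyphenoxy)phenyl formate (not isolated) | COc1cc(OC=O)cc(OC)c1Oc1cc(OC)c(OC)c(OC)c1 | intermediate
24 | 3,5-dimethoxy-4-(3,4,5-trimethoxyphenoxy)phenol | COc1cc(O)cc(OC)c1Oc1cc(OC)c(OC)c(OC)c1 | intermediate
25 | 2-bromo-3,4,5-trimethoxybenzaldehyde | COc1cc(C=O)c(Br)c(OC)c1OC | starting material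
26 | 2-[3,5-dimethoxy-4-(3,4,5-trimethoxyphenoxy)phenoxy]-3,4,5-trimethoxybenzaldehyde | COc1cc(C=O)c(Oc2cc(OC)c(Oc3cc(OC)c(OC)c(OC)c3)c(OC)c2)c(OC)c1OC | intermediate
27 | 2-[3,5-dimethoxy-4-(3,4,5-trimethoxyphenoxy)phenoxy]-3,4,5-trimethoxyphenyl formate (not isolated) | COc1cc(OC=O)c(Oc2cc(OC)c(Oc3cc(OC)c(OC)c(OC)c3)c(OC)c2)c(OC)c1OC | intermediate
28 | 2-[3,5-dimethoxy-4-(3,4,5-trimethoxyphenoxy)phenoxy]-3,4,5-trimethoxyphenol | COc1cc(O)c(Oc2cc(OC)c(Oc3cc(OC)c(OC)c(OC)c3)c(OC)c2)c(OC)c1OC | intermediate
29 | 4-bromo-2-methoxyphenol | COc1cc(Br)ccc1O | starting material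
30 | 4-bromo-2-iodo-6-methoxyphenol | COc1cc(Br)cc(I)c1O | intermediate
31 | 5-bromo-1-iodo-2,3-dimethoxybenzene | COc1cc(Br)cc(I)c1OC | intermediate
32 | 5-bromo-1-{2-[3,5-dimethoxy-4-(3,4,5-trimethoxyphenoxy)phenoxy]-3,4,5-trimethoxyphenoxy}-2,3-dimethoxybenzene | COc1cc(Br)cc(Oc2cc(OC)c(OC)c(OC)c2Oc2cc(OC)c(Oc3cc(OC)c(OC)c(OC)c3)c(OC)c2)c1OC | intermediate
33 | octadecamethyl ether of 35 (every hydroxyl as methoxy) | COc1cc(OC)c(Oc2cc(OC)c(Oc3cc(OC)c(OC)c(OC)c3Oc3cc(OC)c(OC)c(Oc4cc(OC)c(OC)c(OC)c4Oc4cc(OC)c(Oc5cc(OC)c(OC)c(OC)c5)c(OC)c4)c3)c(OC)c2)c(OC)c1 | intermediate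
34 | octadecakis(dibromoboryl) ether of 35 (not isolated, simplest drawing of the boron aryloxides) | BrB(Br)Oc1cc(OB(Br)Br)c(Oc2cc(OB(Br)Br)c(Oc3cc(OB(Br)Br)c(OB(Br)Br)c(OB(Br)Br)c3Oc3cc(OB(Br)Br)c(OB(Br)Br)c(Oc4cc(OB(Br)Br)c(OB(Br)Br)c(OB(Br)Br)c4Oc4cc(OB(Br)Br)c(Oc5cc(OB(Br)Br)c(OB(Br)Br)c(OB(Br)Br)c5)c(OB(Br)Br)c4)c3)c(OB(Br)Br)c2)c(OB(Br)Br)c1 | intermediate
35 | CNP0130704.0: A 2,4,6-trihydroxyphenyl, B 3,5-dihydroxy-1,4-phenylene, C 3,4,5-trihydroxy-1,2-phenylene, D 4,5-dihydroxy-1,3-phenylene, E 3,4,5-trihydroxy-1,2-phenylene, F 3,5-dihydroxy-1,4-phenylene, G 3,4,5-trihydroxyphenyl, joined A–O–B–O–C–O–D–O–E–O–F–O–G (achiral) | Oc1cc(O)c(Oc2cc(O)c(Oc3cc(O)c(O)c(O)c3Oc3cc(O)c(O)c(Oc4cc(O)c(O)c(O)c4Oc4cc(O)c(Oc5cc(O)c(O)c(O)c5)c(O)c4)c3)c(O)c2)c(O)c1 | target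

**Step count**
Total: 19 steps.
Longest linear sequence: 11 steps (1, 2, 3, 4, 5, 6, 7, 9, 10, 18, 19) from syringaldehyde. The tetramer branch (11, 12, 13, 14, 17) joins at step 18. The side branches are step 8 and steps 15–16.

**Steps most likely to fail**

Step 4 (labelled step).
- What may go wrong:
  - Deprotonation of 6 may quench its electrophilicity.
  - Compound 7 may self-condense by aldol and Claisen pathways faster than it is acylated.
  - Acyl transfer may stall at open-chain or O-acylated stages that fragment by retro-Claisen cleavage.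
- Fallback: known chemistry, with ring A brought in as an intact arene.
- Setting out from phenol 4, Ullmann coupling with bromoaldehyde 21 (CuI, picolinic acid, K3PO4, DMSO, 90 °C, as in step 11) should give 4-[4-(benzyloxy)-3,5-dimethoxyphenoxy]-3,5-dimethoxybenzaldehyde F1.
- Baeyer–Villiger oxidation with mCPBA leads by way of 4-[4-(benzyloxy)-3,5-dimethoxyphenoxy]-3,5-dimethoxyphenyl formate F2 and catalytic K2CO3 in MeOH to 4-[4-(benzyloxy)-3,5-dimethoxyphenoxy]-3,5-dimethoxyphenol F3.
- O-methylation (Me2SO4, K2CO3, acetone) comes back to the route at 12.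

Step 18.
- What may go wrong: C–O bond formation between the di-ortho-substituted phenoxide of 19 and the electron-rich bromide may be slow. Hydrodebromination of 32 and oxidative degradation of 19 could then take over.
- Fallback: the last ether made is changed from C–D to D–E. The hindered phenol then meets a small aryl iodide used in excess, and the final union uses the less hindered phenol 28.
- The isomeric ring D unit is prepared from 2-bromo-6-methoxyphenol. Para-iodination (NIS, MeCN) gives 2-bromo-4-iodo-6-methoxyphenol F4, and methylation (MeI, K2CO3) gives 1-bromo-5-iodo-2,3-dimethoxybenzene F5.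
- Setting out from 19, iodide-selective Ullmann coupling with F5 should give 1-bromo-5-{6-[2,6-dimethoxy-4-(2,4,6-trimethoxyphenoxy)phenoxy]-2,3,4-trimethoxyphenoxy}-2,3-dimethoxybenzene F6.
- A second Ullmann coupling of F6 with phenol 28 comes back to the route at 33.

Step 19.
- What may go wrong:
  - Ether cleavage may stay incomplete once partly demethylated boron chelates precipitate.
  - The pyrogallol-type rings may oxidise in air during isolation of the very polar free phenol.
- Fallback: derivatise, purify, then release.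
- Setting out from 33, the crude BBr3 product is not purified. It is peracetylated at once (Ac2O, pyridine, Ar) to the octadecaacetate of the target F7.
- F7 is stable and can be chromatographed on silica. Under-demethylated fractions can be separated there and resubmitted to BBr3.
- Acid-catalysed methanolysis of pure F7 (AcCl cat., degassed MeOH, rt to 40 °C) and evaporation come back to the route at 35.

**Further compounds**
F1 | step 4 | 4-[4-(benzyloxy)-3,5-dimethoxyphenoxy]-3,5-dimethoxybenzaldehyde | COc1cc(C=O)cc(OC)c1Oc1cc(OC)c(OCc2ccccc2)c(OC)c1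
F2 | step 4 | 4-[4-(benzyloxy)-3,5-dimethoxyphenoxy]-3,5-dimethoxyphenyl formate | COc1cc(OC=O)cc(OC)c1Oc1cc(OC)c(OCc2ccccc2)c(OC)c1
F3 | step 4 | 4-[4-(benzyloxy)-3,5-dimethoxyphenoxy]-3,5-dimethoxyphenol | COc1cc(O)cc(OC)c1Oc1cc(OC)c(OCc2ccccc2)c(OC)c1
F4 | step 18 | 2-bromo-4-iodo-6-methoxyphenol | COc1cc(I)cc(Br)c1O
F5 | step 18 | 1-bromo-5-iodo-2,3-dimethoxybenzene | COc1cc(I)cc(Br)c1OC
F6 | step 18 | 1-bromo-5-{6-[2,6-dimethoxy-4-(2,4,6-trimethoxyphenoxy)phenoxy]-2,3,4-trimethoxyphenoxy}-2,3-dimethoxybenzene | COc1cc(Oc2c(OC)c(OC)c(OC)cc2Oc2c(OC)cc(Oc3c(OC)cc(OC)cc3OC)cc2OC)cc(Br)c1OC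
F7 | step 19 | octadecaacetate of the target | CC(=O)Oc1cc(OC(C)=O)c(Oc2cc(OC(C)=O)c(Oc3cc(OC(C)=O)c(OC(C)=O)c(OC(C)=O)c3Oc3cc(OC(C)=O)c(OC(C)=O)c(Oc4cc(OC(C)=O)c(OC(C)=O)c(OC(C)=O)c4Oc4cc(OC(C)=O)c(Oc5cc(OC(C)=O)c(OC(C)=O)c(OC(C)=O)c5)c(OC(C)=O)c4)c3)c(OC(C)=O)c2)c(OC(C)=O)c1
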